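**Plan**
- Retrosynthesis: the C7–C7' biaryl bond (monomer numbering) is cut first, giving two identical 5-bromodianellidin units. Ring A of each unit is then cut at C1–C2 and C3–C4 into an ortho-toluate and a five-carbon vinylogous ester.
- Forward: a bromine is placed para to the methoxy group of the benzoate (future ring B), and ring A is annulated onto it by Michael addition, Claisen closure and loss of methanol. O8 is then unmasked, the two naphthalenes are joined by a biomimetic dehydrodimerisation, and the two bromines are removed.
- Enabling feature: the peri C1–OH/C8–OH pair gives an aryloxyl radical with spin density on C7 and C5 of ring B. C5 carries the bromine, C2 the acetyl group, and C4 is walled in by the C3 methyl and the peri bromine, so C7 is the only carbon that can couple and rearomatise.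
- Stereochemistry: the target has no stereocentre, and its axis (two OH groups and two H atoms ortho to it) is not configurationally stable, so nothing has to be controlled.

Key step: step 4

Remark: positions are given in monomer (dianellidin) numbering (C1–OH, C2–acetyl, C3–CH3, C8–OH); in the binaphthalene names of the dimers, monomer C7 is C2 and monomer C5 is C4. Compounds 1 and 3 are taken to be catalogue chemicals.

**Step 1**
Reactants: 1 ethyl 2-methoxy-6-methylbenzoate
Product: 2 ethyl 3-bromo-6-methoxy-2-methylbenzoate
Conditions: NBS (1.05 equiv), MeCN, 0 °C to rt, dark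
Reagents that add atoms: N-bromosuccinimide, O=C1CCC(=O)N1Br
Why: Electrophilic aromatic bromination under polar, initiator-free conditions should go para to the methoxy group (the carbon also ortho to the methyl group), the site at which this arene class is known to brominate, and should leave the benzylic methyl untouched.

**Step 2**
Reactants: 2 ethyl 3-bromo-6-methoxy-2-methylbenzoate; 3 (E)-4-methoxypent-3-en-2-one
Product: 6 1-(5-bromo-1-hydroxy-8-methoxy-3-methylnaphthalen-2-yl)ethanone, via lithiated toluate 4 (not isolated), via methoxytetralone 5 (not isolated)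
Conditions: LDA (2.2 equiv), THF, −78 °C; then 3, −78 °C to rt; 1 M HCl
Reagents that add atoms: none
Why: Staunton–Weinreb annulation: lateral lithiation gives benzylic anion 4, which adds in Michael fashion to the β-carbon of vinylogous ester 3; the enolate closes ring A by Claisen attack on the ethyl ester to give 5, and E1cB loss of methoxide followed by enolisation aromatises ring A with the new 1-OH chelated to the acetyl group.

**Step 3**
Reactants: 6 1-(5-bromo-1-hydroxy-8-methoxy-3-methylnaphthalen-2-yl)ethanone
Product: 8 1-(5-bromo-1,8-dihydroxy-3-methylnaphthalen-2-yl)ethanone, via cyclic bromoborate 7 (not isolated)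
Conditions: BBr3 (3 equiv), CH2Cl2, −78 °C to 0 °C; then H2O
Reagents that add atoms: none
Why: Lewis-acid ether cleavage: BBr3 binds O1 with loss of HBr, bromide then removes the methyl group of the peri O8 ether within the chelate to give cyclic bromoborate 7, and water hydrolyses it; the aryl bromide and the aryl ketone are inert.

**Step 4**
Reactants: 8 1-(5-bromo-1,8-dihydroxy-3-methylnaphthalen-2-yl)ethanone (two molecules)
Product: 10 1,1'-(4,4'-dibromo-1,1',8,8'-tetrahydroxy-6,6'-dimethyl-[2,2'-binaphthalene]-7,7'-diyl)diethanone, via bis-dienone 9 (not isolated)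
Conditions: (t-BuO)2 (0.6 equiv), PhCl, reflux, Ar
Reagents that add atoms: none
Why: Thermolysis of the peroxide gives tert-butoxyl radicals that abstract a phenolic hydrogen from the peri-diol of 8, and two of the resulting aryloxyl radicals (spin on O8, C7 and C5) combine carbon to carbon at C7 to give bis-dienone 9, which enolises twice to binaphthol 10. The closest known reaction type is the oxidative ortho,ortho dehydrodimerisation of 3-substituted 1-naphthols to 2,2'-bi-1-naphthols with di-tert-butyl peroxide or FeCl3, and the step copies the presumed biosynthetic phenol coupling of two dianellidin units. No ring is closed. No stereocentre is left: the two sp3 carbons of 9 vanish on enolisation, and the new axis, flanked by two OH groups and two hydrogens, rotates freely. The step needs coupling at C7 in preference to C5, C4, C2 and oxygen, and the substrate should secure it because C5 (para to O8) carries the bromine, C2 carries the acetyl group so that an adduct there cannot rearomatise and dissociates again, C4 is crowded between the C3 methyl and the peri bromine, and only the C7–C7' adduct can tautomerise to a stable arene. Over-oxidation should be limited by using little more than half an equivalent of peroxide and by hydrogen-atom exchange between product-derived radicals, which have no open coupling site, and unreacted 8.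

**Step 5**
Reactants: 10 1,1'-(4,4'-dibromo-1,1',8,8'-tetrahydroxy-6,6'-dimethyl-[2,2'-binaphthalene]-7,7'-diyl)diethanone
Product: 12 stypandrol (1,1'-(1,1',8,8'-tetrahydroxy-6,6'-dimethyl-[2,2'-binaphthalene]-7,7'-diyl)diethanone), via monobromide 11 (not isolated)
Conditions: H2 (1 atm), 10% Pd/C, NaOAc (2.5 equiv), EtOAc–MeOH, rt; then dilute HCl
Reagents that add atoms: none
Why: Catalytic hydrogenolysis of the two aryl C–Br bonds on zerovalent palladium (oxidative addition, hydride transfer, reductive elimination) with NaOAc taking up the HBr; the hindered, hydrogen-bonded aryl ketones and the naphthalene rings should not be reduced at 1 atm and room temperature.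

**Compound list**
1 | ethyl 2-methoxy-6-methylbenzoate | CCOC(=O)c1c(C)cccc1OC | starting material
2 | ethyl 3-bromo-6-methoxy-2-methylbenzoate | CCOC(=O)c1c(C)c(Br)ccc1OC | intermediate
3 | (E)-4-methoxypent-3-en-2-one | CO/C(C)=C/C(C)=O | starting material
4 | ethyl 3-bromo-2-(lithiomethyl)-6-methoxybenzoate (lithiated toluate) | CCOC(=O)c1c(C[Li])c(Br)ccc1OC | intermediate
5 | 2-acetyl-5-bromo-3,8-dimethoxy-3-methyl-3,4-dihydronaphthalen-1(2H)-one (methoxytetralone, present as its lithium enolate, mixture of diastereomers, both stereocentres lost on aromatisation) | CC(=O)C1C(=O)c2c(OC)ccc(Br)c2CC1(C)OC | intermediate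
6 | 1-(5-bromo-1-hydroxy-8-methoxy-3-methylnaphthalen-2-yl)ethanone | CC(=O)c1c(C)cc2c(Br)ccc(OC)c2c1O | intermediate
7 | cyclic bromoborate of 8: O1 and O8 bridged by B–Br in a naphtho[1,8-de][1,3,2]dioxaborinine ring, acetyl, methyl and ring bromine unchanged | CC(=O)c1c(C)cc2c(Br)ccc3OB(Br)Oc1c23 | intermediate
8 | 1-(5-bromo-1,8-dihydroxy-3-methylnaphthalen-2-yl)ethanone (5-bromodianellidin) | CC(=O)c1c(C)cc2c(Br)ccc(O)c2c1O | intermediate
9 | bis-dienone: C7–C7' linked bis(8-oxo-7,8-dihydronaphthalene) keto tautomer of 10, mixture of diastereomers, both stereocentres lost on enolisation | CC(=O)c1c(C)cc2C(Br)=CC(C3C=C(Br)c4cc(C)c(C(C)=O)c(O)c4C3=O)C(=O)c2c1O | intermediate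
10 | 1,1'-(4,4'-dibromo-1,1',8,8'-tetrahydroxy-6,6'-dimethyl-[2,2'-binaphthalene]-7,7'-diyl)diethanone | CC(=O)c1c(C)cc2c(Br)cc(-c3cc(Br)c4cc(C)c(C(C)=O)c(O)c4c3O)c(O)c2c1O | intermediate
11 | 1,1'-(4-bromo-1,1',8,8'-tetrahydroxy-6,6'-dimethyl-[2,2'-binaphthalene]-7,7'-diyl)diethanone (monobromide) | CC(=O)c1c(C)cc2c(Br)cc(-c3ccc4cc(C)c(C(C)=O)c(O)c4c3O)c(O)c2c1O | intermediate
12 | stypandrol, 1,1'-(1,1',8,8'-tetrahydroxy-6,6'-dimethyl-[2,2'-binaphthalene]-7,7'-diyl)diethanone | CC(=O)c1c(C)cc2ccc(-c3ccc4cc(C)c(C(C)=O)c(O)c4c3O)c(O)c2c1O | target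

**Summary**
Total step count: 5. Longest linear sequence: 5 steps (1 → 2 → 6 → 8 → 10 → 12).

**Steps most likely to fail**

1. Step 4. What may go wrong: radical combination at the wrong atom (ipso attack at the bromine-bearing C5 with loss of bromine, or carbon–oxygen coupling) and over-oxidation of the electron-rich binaphthol. The fallback sets out from 8 and comes back at 10, and replaces the radical coupling by a reductive coupling of a C7 halide. Iodination of 8 ortho to the C8 hydroxyl (NIS, cat. TsOH, MeCN, rt) should give 1-(5-bromo-1,8-dihydroxy-7-iodo-3-methylnaphthalen-2-yl)ethanone F1. O-Methylation of both phenols (MeI, K2CO3, DMF, 60 °C) should give 1-(5-bromo-7-iodo-1,8-dimethoxy-3-methylnaphthalen-2-yl)ethanone F2. A classical Ullmann coupling at the C–I bond (Cu powder, DMF, 150 °C; the aryl bromide reacts far more slowly) should give 1,1'-(4,4'-dibromo-1,1',8,8'-tetramethoxy-6,6'-dimethyl-[2,2'-binaphthalene]-7,7'-diyl)diethanone F3. BBr3 in CH2Cl2 then cleaves the four methyl ethers to 10.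

2. Step 2. What may go wrong: proton transfer from the enolisable methyl groups of 3 to anion 4, and 1,2-addition to the ketone followed by lactonisation, both competing with conjugate addition at the fully substituted β-carbon. The fallback sets out from 2 and comes back at 6, and separates ring closure from aromatisation. Anion 4 (LDA, THF, −78 °C) is added to (E)-pent-3-en-2-one (C/C=C/C(C)=O), a β-monosubstituted enone for which the tandem Michael–Dieckmann reaction is the standard case. This should give racemic 2-acetyl-5-bromo-8-methoxy-3-methyl-3,4-dihydronaphthalen-1(2H)-one F4. Dehydrogenation with DDQ (dioxane, reflux) then aromatises ring A to 6.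

3. Step 5. What may go wrong: slow or incomplete hydrogenolysis through binding of the catalyst by the chelating peri-diols, over-reduction of the aryl ketones on forcing, and air oxidation of the phenolate during handling. The fallback sets out from 10 and comes back at 12, and masks the four phenols before the reduction. Peracetylation (Ac2O, pyridine, DMAP, 60 °C) should give 7,7'-diacetyl-4,4'-dibromo-6,6'-dimethyl-[2,2'-binaphthalene]-1,1',8,8'-tetrayl tetraacetate F5. Hydrogenolysis (H2, 10% Pd/C, NaOAc, EtOAc, rt) should give 7,7'-diacetyl-6,6'-dimethyl-[2,2'-binaphthalene]-1,1',8,8'-tetrayl tetraacetate F6. Methanolysis (cat. K2CO3, degassed MeOH, then dilute HCl) releases 12.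

**Further compounds**
F1 | step 4 | 1-(5-bromo-1,8-dihydroxy-7-iodo-3-methylnaphthalen-2-yl)ethanone | CC(=O)c1c(C)cc2c(Br)cc(I)c(O)c2c1O
F2 | step 4 | 1-(5-bromo-7-iodo-1,8-dimethoxy-3-methylnaphthalen-2-yl)ethanone | CC(=O)c1c(C)cc2c(Br)cc(I)c(OC)c2c1OC
F3 | step 4 | 1,1'-(4,4'-dibromo-1,1',8,8'-tetramethoxy-6,6'-dimethyl-[2,2'-binaphthalene]-7,7'-diyl)diethanone | CC(=O)c1c(C)cc2c(Br)cc(-c3cc(Br)c4cc(C)c(C(C)=O)c(OC)c4c3OC)c(OC)c2c1OC
F4 | step 2 | 2-acetyl-5-bromo-8-methoxy-3-methyl-3,4-dihydronaphthalen-1(2H)-one (racemic) | CC(=O)C1C(C)Cc2c(Br)ccc(OC)c2C1=O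
F5 | step 5 | 7,7'-diacetyl-4,4'-dibromo-6,6'-dimethyl-[2,2'-binaphthalene]-1,1',8,8'-tetrayl tetraacetate | CC(=O)c1c(C)cc2c(Br)cc(-c3cc(Br)c4cc(C)c(C(C)=O)c(OC(C)=O)c4c3OC(C)=O)c(OC(C)=O)c2c1OC(C)=O
F6 | step 5 | 7,7'-diacetyl-6,6'-dimethyl-[2,2'-binaphthalene]-1,1',8,8'-tetrayl tetraacetate (stypandrol tetraacetate) | CC(=O)c1c(C)cc2ccc(-c3ccc4cc(C)c(C(C)=O)c(OC(C)=O)c4c3OC(C)=O)c(OC(C)=O)c2c1OC(C)=O
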